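The route rests on the C4'–C5' bond of the side chain C2–C1'H2–C2'H2–C3'H=C4'(CH3)–C5'H2–C6'H2–C7'H=C8'(CH3)CO2Me. This chain hangs on C2 of the chroman (benzene ring A, dihydropyran ring B). The feature exploited is the (E)-trisubstituted C3'=C4' alkene, whose C4' carries CH3 and C5'. A Zweifel olefination joins a C5'–C7' boronic ester to C4'. Through anti 1,2-migration and anti elimination it inverts the alkene geometry in the same operation. The precursor is therefore the wrong-looking (Z)-4'-iodoalkene, one Wittig step from an aldehyde cut out of a linalool-derived chroman. (R)-Linalool supplies C2 unchanged. A final Still–Gennari olefination adds the (Z)-enoate.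

Key step: step 7

Assumption: (R)-(−)-linalool is used in enantiopure natural grade, because its carbinol carbon becomes C2 of the chroman without any bond to it being broken, and the 3,3-diethoxypropyl pinacol boronic ester is taken as a catalogue compound.

Step 1
Reactants: 1 3-bromo-5-methylphenol
Product: 2 3-bromo-4-iodo-5-methylphenol
Conditions: NIS (1.05 equiv), p-TsOH·H2O (0.2 equiv), MeCN, rt, dark
Reagents that add atoms: N-iodosuccinimide, O=C1CCC(=O)N1I
Why: Electrophilic aromatic iodination with acid-activated NIS should go para to the hydroxyl group, the position activated by both OH (para) and CH3 (ortho), as is usual for 3,5-disubstituted phenols.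

Step 2
Reactants: 2 3-bromo-4-iodo-5-methylphenol
Product: 3 1-bromo-2-iodo-5-(methoxymethoxy)-3-methylbenzene
Conditions: MOMCl (1.3 equiv), i-Pr2NEt (1.5 equiv), CH2Cl2, 0 °C → rt
Reagents that add atoms: chloromethyl methyl ether, COCCl
Why: O-alkylation of the phenol (Williamson-type acetal formation) gives a MOM ether that tolerates base, organolithiums, oxidants and palladium and leaves later in acid.

Step 3
Reactants: 4 (R)-(−)-linalool; 3 1-bromo-2-iodo-5-(methoxymethoxy)-3-methylbenzene
Product: 6 (3R)-1-[2-bromo-4-(methoxymethoxy)-6-methylphenyl]-3,7-dimethyloct-6-en-3-ol, via B-alkyl-9-BBN adduct 5 (not isolated)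
Conditions: 9-BBN-H (2.2 equiv), THF, 0 °C → rt; then 3, PdCl2(dppf) (5 mol %), 3 M aq NaOH, THF, 50 °C
Reagents that add atoms: 9-BBN-H, C1CC2CCCC(C1)B2 (its boron unit stays only in intermediate 5; product 6 keeps only its hydrogen)
Why: 9-BBN hydroborates the monosubstituted vinyl group at its terminus in preference to the trisubstituted alkene, and the B-alkyl Suzuki–Miyaura coupling then takes place at C–I before C–Br, with no bond to the carbinol stereocentre being touched.

Step 4
Reactants: 6 (3R)-1-[2-bromo-4-(methoxymethoxy)-6-methylphenyl]-3,7-dimethyloct-6-en-3-ol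
Product: 7 (2R)-7-(methoxymethoxy)-2,5-dimethyl-2-(4-methylpent-3-en-1-yl)chromane
Conditions: Pd(OAc)2 (5 mol %), 2-(di-tert-butylphosphino)-1,1'-binaphthyl (6 mol %), Cs2CO3 (1.5 equiv), toluene, 80 °C
Reagents that add atoms: none
Why: Intramolecular Buchwald–Hartwig-type C–O coupling closes ring B at the aryl carbon, the tertiary alkoxide has no hydrogen on its carbinol carbon for beta-hydride loss, and the O–C2 bond is never broken, so the configuration is retained.

Step 5
Reactants: 7 (2R)-7-(methoxymethoxy)-2,5-dimethyl-2-(4-methylpent-3-en-1-yl)chromane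
Product: 9 3-[(2S)-7-(methoxymethoxy)-2,5-dimethylchroman-2-yl]propanal, via vicinal diol 8 (not isolated)
Conditions: OsO4 (2 mol %), NaIO4 (4 equiv), 2,6-lutidine (2 equiv), 1,4-dioxane–H2O (3:1), rt
Reagents that add atoms: NaIO4, [Na+].[O-]I(=O)(=O)=O (terminal source of the new oxygen); OsO4, O=[Os](=O)(=O)=O (relays it)
Why: Lemieux–Johnson cleavage, in which OsO4 dihydroxylates the only alkene and periodate splits diol 8 and re-oxidises osmium, leaves the protected ring A and C2 untouched (the descriptor changes by ranking only).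

Step 6
Reactants: 9 3-[(2S)-7-(methoxymethoxy)-2,5-dimethylchroman-2-yl]propanal
Product: 10 (2R)-2-[(3Z)-4-iodopent-3-en-1-yl]-7-(methoxymethoxy)-2,5-dimethylchromane
Conditions: EtPPh3I, n-BuLi, THF, rt; I2, −78 °C; NaN(SiMe3)2, −20 °C; then 9, −78 → −20 °C
Reagents that add atoms: ethyltriphenylphosphonium iodide, CC[P+](c1ccccc1)(c1ccccc1)c1ccccc1.[I-]; iodine, II
Why: Stork–Zhao-type Wittig iodo-olefination with the unstabilised alpha-iodo ylide runs under kinetic control through the cis-oxaphosphetane and should place iodine cis to the C2' chain, giving the (Z)-iodoalkene.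

Step 7
Reactants: 10 (2R)-2-[(3Z)-4-iodopent-3-en-1-yl]-7-(methoxymethoxy)-2,5-dimethylchromane; 11 2-(3,3-diethoxypropyl)-4,4,5,5-tetramethyl-1,3,2-dioxaborolane
Product: 15 (2R)-2-[(3E)-7,7-diethoxy-4-methylhept-3-en-1-yl]-7-(methoxymethoxy)-2,5-dimethylchromane, via alkenyllithium 12 (not isolated), via lithium alkenylboronate 13 (not isolated), via beta-iodoalkyl boronic ester 14 (not isolated)
Conditions: t-BuLi (2.0 equiv), Et2O, −78 °C; 11 (1.1 equiv), THF, −78 → 0 °C; I2 (1.2 equiv), THF, −78 °C; NaOMe (3 equiv), MeOH, −78 °C → rt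
Reagents that add atoms: t-BuLi, CC(C)(C)[Li] (lithium of 12 and 13 only); iodine, II (iodine of 14 only); none of these atoms stays in 15
Why: Iodine–lithium exchange on 10 keeps the alkene geometry, so 12 carries lithium cis to the C2' chain, and its addition to the empty orbital on boron of 11 gives the tetracoordinate boronate 13. Iodine attacks the electron-rich C3'=C4' bond of 13 to form an iodonium ion, and the 3,3-diethoxypropyl group migrates from boron to C4' antiperiplanar to the breaking C4'–I bond, which makes the C4'–C5' bond and sets the two transient stereocentres of 14 (C3' and C4') by overall anti addition, controlled by the alkene geometry alone. Methoxide then binds to boron and triggers antiperiplanar loss of boron and iodide, so the new alkyl group ends up trans to the C2' chain and the (Z)-iodide becomes the (E)-alkene with inversion. This is a Zweifel olefination, a known stereospecific, transition-metal-free coupling of alkenyllithiums and primary alkyl pinacol boronic esters that also serves for trisubstituted alkenes. No ring is closed and no lasting stereocentre is made, and either face of 13 may react because both face isomers of 14 collapse to the same alkene while C2 is remote and untouched. The step needs exchange to outrun ortho-lithiation beside the MOM ether (secured by the very fast exchange of an alkenyl iodide at −78 °C and exactly two equivalents of t-BuLi), carbon rather than oxygen migration (secured by the pinacol ligand), and iodination of the boronate rather than of ring A (secured by the much higher nucleophilicity of the anionic alkenylboronate and a near-stoichiometric charge of iodine).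

Step 8
Reactants: 15 (2R)-2-[(3E)-7,7-diethoxy-4-methylhept-3-en-1-yl]-7-(methoxymethoxy)-2,5-dimethylchromane
Product: 16 (4E)-7-[(2R)-7-hydroxy-2,5-dimethylchroman-2-yl]-4-methylhept-4-enal
Conditions: 3 M aq HCl–THF (1:2), high dilution, 45 °C
Reagents that add atoms: water, O
Why: Specific-acid acetal hydrolysis removes the diethyl acetal and the aryl MOM ether in one operation, under acidity too low to protonate the trisubstituted alkene or to ionise the tertiary O–C2 bond.

Step 9
Reactants: 17 methyl 2-[bis(2,2,2-trifluoroethoxy)phosphoryl]acetate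
Product: 19 methyl 2-[bis(2,2,2-trifluoroethoxy)phosphoryl]propanoate (racemic), via sodium phosphonoacetate carbanion 18 (not isolated)
Conditions: NaH (1.0 equiv), THF, 0 °C; MeI (1.05 equiv), 0 °C → rt
Reagents that add atoms: iodomethane, CI; NaH, [Na+].[H-] (sodium of 18 only)
Why: SN2 C-alkylation of the stabilised phosphonate carbanion, with one equivalent of a non-nucleophilic base limiting double methylation and sparing the P–O esters.

Step 10
Reactants: 16 (4E)-7-[(2R)-7-hydroxy-2,5-dimethylchroman-2-yl]-4-methylhept-4-enal; 19 methyl 2-[bis(2,2,2-trifluoroethoxy)phosphoryl]propanoate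
Product: 21 methyl (2Z,6E)-9-[(2R)-7-hydroxy-2,5-dimethyl-3,4-dihydro-2H-chromen-2-yl]-2,6-dimethylnona-2,6-dienoate, via potassium phosphonate carbanion 20 (not isolated)
Conditions: 19 (2.5 equiv), KN(SiMe3)2 (2.4 equiv), 18-crown-6 (5 equiv), THF, −78 °C; then 16, −78 °C; aq NH4Cl
Reagents that add atoms: KN(SiMe3)2, C[Si](C)(C)[N-][Si](C)(C)C.[K+] (potassium of 20 only)
Why: In the Still–Gennari olefination the electron-poor bis(trifluoroethyl) phosphonate and the dissociated potassium/18-crown-6 ion pair make elimination from the kinetic adduct faster than its reversal, which should give the (Z)-2-methylenoate, while surplus carbanion only holds the phenol as phenoxide until work-up.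

Compound list
1 | 3-bromo-5-methylphenol | Cc1cc(O)cc(Br)c1 | starting material
2 | 3-bromo-4-iodo-5-methylphenol | Cc1cc(O)cc(Br)c1I | intermediate
3 | 1-bromo-2-iodo-5-(methoxymethoxy)-3-methylbenzene | COCOc1cc(C)c(I)c(Br)c1 | intermediate
4 | (R)-(−)-linalool, (3R)-3,7-dimethylocta-1,6-dien-3-ol | C=C[C@](C)(O)CCC=C(C)C | starting material
5 | (3S)-1-(9-borabicyclo[3.3.1]nonan-9-yl)-3,7-dimethyloct-6-en-3-ol (same spatial arrangement as 4, descriptor changed by ranking only) | CC(C)=CCC[C@@](C)(O)CCB1C2CCCC1CCC2 | intermediate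
6 | (3R)-1-[2-bromo-4-(methoxymethoxy)-6-methylphenyl]-3,7-dimethyloct-6-en-3-ol | CC(C)=CCC[C@@](C)(O)CCc1c(C)cc(OCOC)cc1Br | intermediate
7 | (2R)-7-(methoxymethoxy)-2,5-dimethyl-2-(4-methylpent-3-en-1-yl)chromane | CC(C)=CCC[C@]1(C)CCc2c(C)cc(OCOC)cc2O1 | intermediate
8 | 5-[(2S)-7-(methoxymethoxy)-2,5-dimethylchroman-2-yl]-2-methylpentane-2,3-diol (both epimers at the secondary carbinol) | CC(C)(O)C(O)CC[C@]1(C)CCc2c(C)cc(OCOC)cc2O1 | intermediate
9 | 3-[(2S)-7-(methoxymethoxy)-2,5-dimethylchroman-2-yl]propanal | O=CCC[C@]1(C)CCc2c(C)cc(OCOC)cc2O1 | intermediate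
10 | (2R)-2-[(3Z)-4-iodopent-3-en-1-yl]-7-(methoxymethoxy)-2,5-dimethylchromane (iodine cis to the chain) | I/C(C)=C\CC[C@]1(C)CCc2c(C)cc(OCOC)cc2O1 | intermediate
11 | 2-(3,3-diethoxypropyl)-4,4,5,5-tetramethyl-1,3,2-dioxaborolane | CCOC(CCB1OC(C)(C)C(C)(C)O1)OCC | starting material
12 | alkenyllithium from 10, lithium at C4' cis to the C2' chain, (2R) | [Li]/C(C)=C\CC[C@]1(C)CCc2c(C)cc(OCOC)cc2O1 | intermediate
13 | lithium (alkenyl)(3,3-diethoxypropyl)pinacolatoborate, boron at C4' cis to the C2' chain, (2R) | CCOC(CC[B-]1(/C(C)=C\CC[C@]2(C)CCc3c(C)cc(OCOC)cc3O2)OC(C)(C)C(C)(C)O1)OCC.[Li+] | intermediate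
14 | (2S)-2-[(3S,4S)-7,7-diethoxy-3-iodo-4-methyl-4-(4,4,5,5-tetramethyl-1,3,2-dioxaborolan-2-yl)heptyl]-7-(methoxymethoxy)-2,5-dimethylchromane (drawn; the (3R,4R) face isomer forms beside it and gives the same alkene) | CCOC(CC[C@@](C)(B1OC(C)(C)C(C)(C)O1)[C@@H](I)CC[C@]1(C)CCc2c(C)cc(OCOC)cc2O1)OCC | intermediate
15 | (2R)-2-[(3E)-7,7-diethoxy-4-methylhept-3-en-1-yl]-7-(methoxymethoxy)-2,5-dimethylchromane | CCOC(CC/C(C)=C/CC[C@]1(C)CCc2c(C)cc(OCOC)cc2O1)OCC | intermediate
16 | (4E)-7-[(2R)-7-hydroxy-2,5-dimethylchroman-2-yl]-4-methylhept-4-enal | O=CCC/C(C)=C/CC[C@]1(C)CCc2c(C)cc(O)cc2O1 | intermediate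
17 | methyl 2-[bis(2,2,2-trifluoroethoxy)phosphoryl]acetate | COC(=O)CP(=O)(OCC(F)(F)F)OCC(F)(F)F | starting material
18 | sodium carbanion of 17 | COC(=O)[CH-]P(=O)(OCC(F)(F)F)OCC(F)(F)F.[Na+] | intermediate
19 | methyl 2-[bis(2,2,2-trifluoroethoxy)phosphoryl]propanoate (racemic; the centre is lost on deprotonation) | COC(=O)C(C)P(=O)(OCC(F)(F)F)OCC(F)(F)F | intermediate
20 | potassium carbanion of 19 | COC(=O)[C-](C)P(=O)(OCC(F)(F)F)OCC(F)(F)F.[K+] | intermediate
21 | methyl (2Z,6E)-9-[(2R)-7-hydroxy-2,5-dimethyl-3,4-dihydro-2H-chromen-2-yl]-2,6-dimethylnona-2,6-dienoate | COC(=O)/C(C)=C\CC/C(C)=C/CC[C@]1(C)CCc2c(C)cc(O)cc2O1 | target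

Total step count: 10. Longest linear sequence: 9 (steps 1–8 and 10, from 1).

Steps most likely to fail

Step 7 (key step).
- What may go wrong:
  - ortho-lithiation of ring A beside the MOM ether;
  - protonation of the alkenyllithium before it reaches boron;
  - electrophilic iodination of ring A;
  - leakage of the migration–elimination sequence into a non-stereospecific path.
- Fallback (sets out from 9, returns at 16): the same C4'–C5' bond is made by stereoretentive palladium catalysis on a geminal dihalide instead of by a 1,2-metallate shift. Aldehyde 9 is converted with PPh3/CCl4 into the 1,1-dichloroalkene F1. A trans-selective Negishi monoalkylation with commercial 2-(1,3-dioxolan-2-yl)ethylzinc bromide under PdCl2(DPEphos) replaces only the chlorine trans to the chain and gives the (Z)-chloroalkene F2. A second Negishi coupling with Me2Zn under Pd(P(t-Bu)3)2 exchanges the remaining chlorine for methyl with retention and gives the (E)-alkene dioxolane F3. The acid conditions of step 8 convert F3 into 16.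

Step 6.
- What may go wrong:
  - enolisation of 9 by the basic ylide;
  - loss of iodine from the ylide, so that the plain ethylidene Wittig reaction competes;
  - poor control of the alkene geometry, which step 7 would pass on faithfully.
- Fallback (sets out from 9, returns at 15): the opposite alkenyl iodide is made from an alkyne and joined with retention. Corey–Fuchs olefination (CBr4, PPh3) gives the 1,1-dibromoalkene F4. Treatment with n-BuLi and then MeI gives the methyl alkyne F5. Syn hydrozirconation with excess Cp2Zr(H)Cl, which equilibrates zirconium to the less hindered methyl-bearing carbon, gives the alkenylzirconocene chloride F6, and iodinolysis gives the (E)-iodoalkene F7. A B-alkyl Suzuki–Miyaura coupling (PdCl2(dppf), aq NaOH, THF) with the 9-BBN adduct of acrolein diethyl acetal F8 gives 15.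

Step 8.
- What may go wrong:
  - acid-promoted condensation of the freed aldehyde, or of the released formaldehyde, with the electron-rich ring A once the phenol is free;
  - incomplete MOM cleavage under conditions mild enough for the alkene.
- Fallback (sets out from 15, returns at 21): the two acetals are removed at different stages, so that aldehyde and free phenol never meet in acid. Pyridinium p-toluenesulfonate in wet acetone hydrolyses only the diethyl acetal and gives the MOM-protected aldehyde F9. Still–Gennari olefination with carbanion 20 as in step 10 gives the MOM-protected dienoate F10. HCl in methanol then transfers the MOM group to the solvent and gives 21.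

Further compounds
F1 | step 7 | (2R)-2-(4,4-dichlorobut-3-en-1-yl)-7-(methoxymethoxy)-2,5-dimethylchromane | ClC(Cl)=CCC[C@]1(C)CCc2c(C)cc(OCOC)cc2O1
F2 | step 7 | (2R)-2-[(3Z)-4-chloro-6-(1,3-dioxolan-2-yl)hex-3-en-1-yl]-7-(methoxymethoxy)-2,5-dimethylchromane | Cl/C(CCC1OCCO1)=C\CC[C@]1(C)CCc2c(C)cc(OCOC)cc2O1
F3 | step 7 | (2R)-2-[(3E)-6-(1,3-dioxolan-2-yl)-4-methylhex-3-en-1-yl]-7-(methoxymethoxy)-2,5-dimethylchromane | O1CCOC1CC/C(C)=C/CC[C@]1(C)CCc2c(C)cc(OCOC)cc2O1
F4 | step 6 | (2R)-2-(4,4-dibromobut-3-en-1-yl)-7-(methoxymethoxy)-2,5-dimethylchromane | BrC(Br)=CCC[C@]1(C)CCc2c(C)cc(OCOC)cc2O1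
F5 | step 6 | (2R)-7-(methoxymethoxy)-2,5-dimethyl-2-(pent-3-yn-1-yl)chromane | CC#CCC[C@]1(C)CCc2c(C)cc(OCOC)cc2O1
F6 | step 6 | alkenylzirconocene chloride from F5, zirconium at C4' trans to the chain, (2R) | C/C(=C\CC[C@]1(C)CCc2c(C)cc(OCOC)cc2O1)[Zr](Cl)(C1C=CC=C1)C1C=CC=C1
F7 | step 6 | (2R)-2-[(3E)-4-iodopent-3-en-1-yl]-7-(methoxymethoxy)-2,5-dimethylchromane | C/C(I)=C\CC[C@]1(C)CCc2c(C)cc(OCOC)cc2O1
F8 | step 6 | 9-(3,3-diethoxypropyl)-9-borabicyclo[3.3.1]nonane | CCOC(CCB1C2CCCC1CCC2)OCC
F9 | step 8 | (4E)-7-[(2R)-7-(methoxymethoxy)-2,5-dimethylchroman-2-yl]-4-methylhept-4-enal | O=CCC/C(C)=C/CC[C@]1(C)CCc2c(C)cc(OCOC)cc2O1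
F10 | step 8 | methyl (2Z,6E)-9-[(2R)-7-(methoxymethoxy)-2,5-dimethylchroman-2-yl]-2,6-dimethylnona-2,6-dienoate | COC(=O)/C(C)=C\CC/C(C)=C/CC[C@]1(C)CCc2c(C)cc(OCOC)cc2O1
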